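**Plan**

- Retrosynthetic cuts: the two quinone–heteroatom bonds of the thiazine dioxide (to hypotaurine); the quinone (to a 1,4-dimethoxynaphthalene); the enol O–C(=O) bond of the seven-membered lactone (to an aldehyde acid); the exocyclic enol carbon (one-carbon homologation of a ring A ketone); in ring A the ring C=C bond and the bond from the quaternary carbon to its ring CH2 (to acrolein and an enol lactone); the aryl–C bond (ketone α-arylation).
- Forward order: naphthalene with masked quinone → six-membered enol lactone (isocoumarin) → ring A → seven-membered dienol lactone → quinone → thiazine dioxide.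
- Enabling feature: in ring A the carbon that carries the exocyclic O–CH= is a masked ketone carbon lying between the benzylic quaternary carbon and the methyl-bearing alkene carbon, and the other three ring carbons (=CH–CH2–CH2) are acrolein. The carboxyl group on the naphthalene carbon ortho to the quaternary carbon, which ends in the seven-membered lactone, can first hold that ketone as an enol lactone whose opening releases one enolate geometry.
- Stereochemistry: the single stereocentre (S, benzylic, quaternary) is set in the Michael half of the key step by a chiral ammonium counter-ion and has no α-hydrogen afterwards.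

Key step: step 4

Remark: whichever of the two pseudo-enantiomeric cinchona-derived catalysts delivers the S centre is used.

Step 1
Reactants: 1 3-bromonaphthalene-2-carboxylic acid
Product: 2 3-bromo-5,8-dioxo-5,8-dihydronaphthalene-2-carboxylic acid
Conditions: CrO3, AcOH/H2O, 60 °C
Reagents that add atoms: chromium trioxide, O=[Cr](=O)=O
Why: Chromic acid oxidation of a naphthalene to the 1,4-naphthoquinone should take place in the unsubstituted ring, because bromine and the carboxyl group deactivate the other ring.

Step 2
Reactants: 2 3-bromo-5,8-dioxo-5,8-dihydronaphthalene-2-carboxylic acid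
Product: 4 methyl 3-bromo-5,8-dimethoxynaphthalene-2-carboxylate, via hydroquinone acid 3 (not isolated)
Conditions: Na2S2O4, EtOAc/H2O, rt; then MeI, K2CO3, DMF, 40 °C
Reagents that add atoms: iodomethane, CI
Why: Dithionite reduction to the hydroquinone and exhaustive O-methylation of both phenols and the carboxylate should mask the quinone as a base-stable dimethyl ether and supply the methyl ester used in step 3.

Step 3
Reactants: 4 methyl 3-bromo-5,8-dimethoxynaphthalene-2-carboxylate; 5 pentan-3-one
Product: 7 3-ethyl-6,9-dimethoxy-4-methyl-1H-benzo[g]isochromen-1-one, via keto ester 6 (not isolated)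
Conditions: Pd2(dba)3 (zerovalent palladium, 2 mol%), Xantphos, K3PO4, pentan-3-one (4 equiv), toluene, 90 °C; then TsOH·H2O (cat.), toluene, reflux
Reagents that add atoms: none
Why: Palladium-catalysed α-arylation of the symmetrical ketone under mild-base conditions that spare the ester should give keto ester 6, whose enol then displaces methanol from the ortho ester (enol lactonisation to the isocoumarin), the excess of ketone suppressing diarylation.

Step 4
Reactants: 7 3-ethyl-6,9-dimethoxy-4-methyl-1H-benzo[g]isochromen-1-one; 8 acrolein
Product: 10 methyl 3-[(1S)-1,3-dimethyl-2-oxocyclohex-3-en-1-yl]-5,8-dimethoxynaphthalene-2-carboxylate, via keto aldehyde 9 (not isolated)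
Conditions: N-(9-anthracenylmethyl)-O-allylcinchoninium or -cinchonidinium bromide (10 mol%; pseudo-enantiomer chosen for the (S)-keto aldehyde), Cs2CO3 (0.3 equiv), MeOH (1.5 equiv), acrolein (2 equiv), toluene/CH2Cl2, −40 °C; then AcOH, removal of excess acrolein, TsOH·H2O, toluene, 70 °C
Reagents that add atoms: methanol, CO
Why: Proposed new method: catalytic methoxide, carried as its chiral ammonium salt, opens the enol lactone of 7 to the methyl ester and so releases the fully substituted ketone enolate with the naphthyl group cis to the enolate oxygen (the geometry also preferred at equilibrium), this enolate adds through its benzylic carbon to acrolein to give 9 after protonation by methanol, and TsOH then condenses the ethyl CH2 of the ketone with the aldehyde and dehydrates to enone 10. The closest known reaction types are the chiral phase-transfer-catalysed Michael additions of cyclic 2-substituted ketone enolates to vinyl ketones and acrolein used in asymmetric Robinson annulations, and the release of enolates from enol esters by alkoxide. Ring A closes by a 6-(enolendo)-exo-trig aldol addition followed by acid-catalysed dehydration. The quaternary stereocentre is formed in the Michael step and is controlled by the cinchona-derived cation, which in the contact ion pair covers one face of the single enolate geometry; it has no α-hydrogen and cannot epimerise later. The step needs site selectivity (benzylic carbon against ethyl CH2 in the Michael step, the reverse in the aldol step) and chemoselectivity against Claisen-type attack of the enolates on the ester: the lactone opening places the enolate only on the benzylic carbon, that carbon is quaternary afterwards so that only the ethyl CH2 can enolise towards the aldehyde, the aldehyde α-carbon could only close a four-membered ring, and methanol should protonate the adduct enolate at −40 °C before it can acylate.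

Step 5
Reactants: 10 methyl 3-[(1S)-1,3-dimethyl-2-oxocyclohex-3-en-1-yl]-5,8-dimethoxynaphthalene-2-carboxylate
Product: 11 methyl 3-[(4S)-4,8-dimethyl-1-oxaspiro[2.5]oct-7-en-4-yl]-5,8-dimethoxynaphthalene-2-carboxylate (both configurations at the spiro carbon)
Conditions: Me3S+ I−, KN(SiMe3)2, THF, −20 °C to rt
Reagents that add atoms: trimethylsulfonium iodide, C[S+](C)C.[I-]
Why: Corey–Chaykovsky epoxidation, in which the small dimethylsulfonium methylide should add 1,2 to the hindered enone carbonyl and close to the spiro vinyl epoxide, the new spiro centre being of no consequence because this carbon becomes sp2 later.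

Step 6
Reactants: 11 methyl 3-[(4S)-4,8-dimethyl-1-oxaspiro[2.5]oct-7-en-4-yl]-5,8-dimethoxynaphthalene-2-carboxylate
Product: 12 methyl 3-[(1R)-2-formyl-1,3-dimethylcyclohex-3-en-1-yl]-5,8-dimethoxynaphthalene-2-carboxylate (both epimers at the formyl-bearing carbon)
Conditions: BF3·OEt2 (0.2 equiv), CH2Cl2, −78 °C
Reagents that add atoms: none
Why: Meinwald rearrangement, in which ionisation at the tertiary allylic epoxide carbon and a 1,2-hydride shift from the CH2O carbon should give the β,γ-unsaturated aldehyde with the ring double bond untouched.

Step 7
Reactants: 12 methyl 3-[(1R)-2-formyl-1,3-dimethylcyclohex-3-en-1-yl]-5,8-dimethoxynaphthalene-2-carboxylate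
Product: 13 3-[(1R)-2-formyl-1,3-dimethylcyclohex-3-en-1-yl]-5,8-dimethoxynaphthalene-2-carboxylic acid
Conditions: LiI, EtOAc, reflux; then dilute HCl
Reagents that add atoms: none
Why: SN2 demethylation of the ester by iodide takes place at the methyl carbon, so it should be indifferent to the hindered carbonyl and run under neutral conditions that leave the enolisable β,γ-unsaturated aldehyde in place.

Step 8
Reactants: 13 3-[(1R)-2-formyl-1,3-dimethylcyclohex-3-en-1-yl]-5,8-dimethoxynaphthalene-2-carboxylic acid
Product: 14 (S)-dimethoxy dienol lactone (ring A and the seven-membered enol lactone of the target, fused to a 1,4-dimethoxynaphthalene in place of the thiazinoquinone)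
Conditions: DCC, DMAP, Et3N, CH2Cl2, 0 °C to rt, high dilution
Reagents that add atoms: none
Why: Enol lactonisation, in which the activated acid should acylate on oxygen the dienolate formed by loss of the doubly activated aldehyde α-hydrogen, closing the seven-membered ring to the conjugated dienol ester (the pattern of cyclocitral enol acetate), while C-acylation at the neopentyl-type carbon is sterically disfavoured.

Step 9
Reactants: 14 (S)-dimethoxy dienol lactone
Product: 15 (S)-naphthoquinone dienol lactone (14 with the dimethoxy ring oxidised to the 1,4-quinone bearing two quinone CH)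
Conditions: (NH4)2Ce(NO3)6, MeCN/H2O, 0 °C
Reagents that add atoms: water, O
Why: Oxidative demethylation of the 1,4-dimethoxyarene by tetravalent cerium should give the naphthoquinone, because the electron-rich dimethoxynaphthalene ring is oxidised far faster than the dienol ester.

Step 10
Reactants: 15 (S)-naphthoquinone dienol lactone; 16 hypotaurine (2-aminoethanesulfinic acid)
Product: 20 CNP0348176.1 (S), via sulfonyl hydroquinone 17 (not isolated), via sulfonyl quinone 18 (not isolated), via cyclised hydroquinone 19 (not isolated)
Conditions: NaH2PO4/Na2HPO4 buffer (pH 6.5)/MeCN/EtOH, rt; N,N'-bis(salicylidene)ethylenediaminocobalt, Co(salen) (divalent cobalt, cat.), O2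
Reagents that add atoms: none
Why: At pH 6.5 the amine of hypotaurine is protonated, so the sulfinate should add first (conjugate addition) to the quinone CH that is β to the more electron-poor carbonyl (the one on the ring carbon para to the lactone carboxyl), after which oxidation to the sulfonyl quinone, intramolecular amine addition and a second oxidation complete the known one-pot thiazine dioxide annulation of quinones with sulfur and nitrogen placed as in the target.

**Compound list**

1 | 3-bromonaphthalene-2-carboxylic acid | OC(=O)c1cc2ccccc2cc1Br | starting material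
2 | 3-bromo-5,8-dioxo-5,8-dihydronaphthalene-2-carboxylic acid | OC(=O)c1cc2C(=O)C=CC(=O)c2cc1Br | intermediate
3 | 3-bromo-5,8-dihydroxynaphthalene-2-carboxylic acid (hydroquinone acid) | OC(=O)c1cc2c(O)ccc(O)c2cc1Br | intermediate
4 | methyl 3-bromo-5,8-dimethoxynaphthalene-2-carboxylate | COC(=O)c1cc2c(OC)ccc(OC)c2cc1Br | intermediate
5 | pentan-3-one | CCC(=O)CC | starting material
6 | methyl 5,8-dimethoxy-3-(3-oxopentan-2-yl)naphthalene-2-carboxylate (racemic keto ester) | CCC(=O)C(C)c1cc2c(OC)ccc(OC)c2cc1C(=O)OC | intermediate
7 | 3-ethyl-6,9-dimethoxy-4-methyl-1H-benzo[g]isochromen-1-one | CCC1=C(C)c2cc3c(OC)ccc(OC)c3cc2C(=O)O1 | intermediate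
8 | acrolein | C=CC=O | starting material
9 | methyl 5,8-dimethoxy-3-[(4S)-4-methyl-1,5-dioxoheptan-4-yl]naphthalene-2-carboxylate (keto aldehyde) | CCC(=O)[C@@](C)(CCC=O)c1cc2c(OC)ccc(OC)c2cc1C(=O)OC | intermediate
10 | methyl 3-[(1S)-1,3-dimethyl-2-oxocyclohex-3-en-1-yl]-5,8-dimethoxynaphthalene-2-carboxylate | CC1=CCC[C@@](C)(c2cc3c(OC)ccc(OC)c3cc2C(=O)OC)C1=O | intermediate
11 | methyl 3-[(4S)-4,8-dimethyl-1-oxaspiro[2.5]oct-7-en-4-yl]-5,8-dimethoxynaphthalene-2-carboxylate (both configurations at the spiro carbon) | CC1=CCC[C@@](C)(c2cc3c(OC)ccc(OC)c3cc2C(=O)OC)C14CO4 | intermediate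
12 | methyl 3-[(1R)-2-formyl-1,3-dimethylcyclohex-3-en-1-yl]-5,8-dimethoxynaphthalene-2-carboxylate (both epimers at the formyl-bearing carbon) | CC1=CCC[C@@](C)(c2cc3c(OC)ccc(OC)c3cc2C(=O)OC)C1C=O | intermediate
13 | 3-[(1R)-2-formyl-1,3-dimethylcyclohex-3-en-1-yl]-5,8-dimethoxynaphthalene-2-carboxylic acid (both epimers at the formyl-bearing carbon) | CC1=CCC[C@@](C)(c2cc3c(OC)ccc(OC)c3cc2C(=O)O)C1C=O | intermediate
14 | (S)-dimethoxy dienol lactone: target skeleton with a 1,4-dimethoxybenzene ring in place of the thiazinoquinone | CC1=CCC[C@]2(C)C1=COC(=O)c1cc3c(OC)ccc(OC)c3cc12 | intermediate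
15 | (S)-naphthoquinone dienol lactone: 14 oxidised to the 1,4-naphthoquinone with two quinone CH | CC1=CCC[C@]2(C)C1=COC(=O)c1cc3C(=O)C=CC(=O)c3cc12 | intermediate
16 | hypotaurine (2-aminoethanesulfinic acid) | NCCS(=O)O | starting material
17 | (S)-sulfonyl hydroquinone: hydroquinone of 15 with SO2CH2CH2NH2 on the ring carbon next to the C–OH carbon that is bonded to the aromatic carbon para to the quaternary centre | CC1=CCC[C@]2(C)C1=COC(=O)c1cc3c(O)c(S(=O)(=O)CCN)cc(O)c3cc12 | intermediate
18 | (S)-sulfonyl quinone: quinone form of 17 | CC1=CCC[C@]2(C)C1=COC(=O)c1cc3C(=O)C(S(=O)(=O)CCN)=CC(=O)c3cc12 | intermediate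
19 | (S)-cyclised hydroquinone: hydroquinone form of the target | CC1=CCC[C@]2(C)C1=COC(=O)c1cc3c(O)c4c(NCCS4(=O)=O)c(O)c3cc12 | intermediate
20 | CNP0348176.1, (S)-configured thiazinoquinone dienol lactone | CC1=CCC[C@]2(C)C1=COC(=O)c1cc3c(cc12)C(=O)C1=C(C3=O)S(=O)(=O)CCN1 | target

**Step count and risks**

Total step count: 10. Longest linear sequence: 10 steps (from 1).

Steps most likely to fail:

Step 4 (Proposed new method). The ion pair may give poor facial selectivity, or the hindered enolate may add too slowly so that acrolein is lost to oligomerisation and the adduct enolate attacks the ester. Fallback with known chemistry, from 7 back to the route at 9: KOMe in THF at −78 °C followed by allyl chloroformate should give the allyl enol carbonate F1 with the same enolate geometry. Decarboxylative asymmetric allylic alkylation with Pd2(dba)3 (zerovalent palladium) and 4-tert-butyl-2-[2-(diphenylphosphanyl)phenyl]-4,5-dihydro-1,3-oxazole (t-BuPHOX, the enantiomer that gives S) in toluene at 25 °C should give the α-allyl ketone F2. Hydroboration with 9-BBN and oxidation with NaBO3 should give the primary alcohol F3, and Dess–Martin oxidation gives 9, which is closed to 10 with TsOH as in the second stage of step 4.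

Step 10. The first conjugate addition may show low or reversed site selectivity between the two quinone CH carbons, which would interchange nitrogen and sulfur. Fallback, from 15 back to the route at 20, amine first: 2-(tritylsulfanyl)ethanamine with CeCl3·7H2O (trivalent cerium, cat.) in EtOH under air should give the aminoquinone F4. The Lewis acid binds the more basic quinone carbonyl (the one on the ring carbon para to the quaternary alkyl group) and so sends the amine to the carbon that must carry nitrogen. TFA/Et3SiH should remove the trityl group to give the thiol F5, which adds to the neighbouring quinone carbon and is reoxidised in air to the thiazine sulfide F6. H2O2 with Na2WO4 (cat.) then oxidises sulfur to the sulfone 20. This fallback helps only if the intrinsic preference is reversed or if the Lewis acid raises it; a low preference under both regimes leaves separation of the isomers.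

Step 6 (with the hindered addition of step 5 before it). The tertiary allylic cation may be captured by the neighbouring ester carbonyl or lose a ring proton instead of undergoing the hydride shift. Fallback, from 10 back to the route at 12: Wittig reaction with methoxymethylenetriphenylphosphorane (MeOCH2PPh3Cl, KN(SiMe3)2, THF, 0 to 50 °C) should give the dienol methyl ether F7 without a cationic intermediate, and hydrolysis with oxalic acid in wet THF at 0 °C should give 12.

**Further compounds**

F1 | step 4 | methyl 5,8-dimethoxy-3-[(2Z)-3-{[(prop-2-en-1-yloxy)carbonyl]oxy}pent-2-en-2-yl]naphthalene-2-carboxylate | CC/C(OC(=O)OCC=C)=C(\C)c1cc2c(OC)ccc(OC)c2cc1C(=O)OC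
F2 | step 4 | methyl 5,8-dimethoxy-3-[(4S)-4-methyl-5-oxohept-1-en-4-yl]naphthalene-2-carboxylate | CCC(=O)[C@@](C)(CC=C)c1cc2c(OC)ccc(OC)c2cc1C(=O)OC
F3 | step 4 | methyl 3-[(4S)-7-hydroxy-4-methyl-3-oxoheptan-4-yl]-5,8-dimethoxynaphthalene-2-carboxylate | CCC(=O)[C@@](C)(CCCO)c1cc2c(OC)ccc(OC)c2cc1C(=O)OC
F4 | step 10 | (S)-aminoquinone: 15 with a 2-(tritylsulfanyl)ethylamino group on the quinone carbon that carries nitrogen in the target | CC1=CCC[C@]2(C)C1=COC(=O)c1cc3C(=O)C=C(NCCSC(c4ccccc4)(c4ccccc4)c4ccccc4)C(=O)c3cc12
F5 | step 10 | (S)-thiol: F4 without the trityl group | CC1=CCC[C@]2(C)C1=COC(=O)c1cc3C(=O)C=C(NCCS)C(=O)c3cc12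
F6 | step 10 | (S)-thiazine sulfide: the target with sulfide in place of sulfone | CC1=CCC[C@]2(C)C1=COC(=O)c1cc3c(cc12)C(=O)C1=C(C3=O)SCCN1
F7 | step 6 | methyl 3-[(1S)-2-(methoxymethylidene)-1,3-dimethylcyclohex-3-en-1-yl]-5,8-dimethoxynaphthalene-2-carboxylate (E/Z mixture) | CC1=CCC[C@@](C)(c2cc3c(OC)ccc(OC)c3cc2C(=O)OC)C1=COC
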